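The route cuts the diaryl ether between the oxygen and C6 of ring A (the phenol ring) while ring A is still a cyclohexenone. The feature exploited is that the aryloxy carbon C6 is ortho to the phenol carbon C1. At the enone stage C6 is therefore the alpha-prime carbon of the C1 ketone and can carry a diazo group. One neutral operation, dirhodium-catalysed carbenoid insertion into the O–H bond of 2,4-dibromophenol (ring B), then makes the C6–O bond without disturbing any of the four C–Br bonds. Its precursor is 2,3-dibromo-6-diazocyclohex-2-en-1-one, made from cyclohexane-1,3-dione, whose C2 and C3 receive the bromines. C4–C5 is dehydrogenated last.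

Key step: step 4

Remark: in every compound ring A is numbered C1 (carbonyl, later phenol carbon), C2 and C3 (bromine-bearing), C4, C5 and C6 (ether carbon); ring B is the 2,4-dibromophenyl ring; the 1,3-dicarbonyl compounds 2 and 5 are drawn as keto forms although they are largely enolised.

Step 1
Reactants: 1 cyclohexane-1,3-dione
Product: 2 2-bromocyclohexane-1,3-dione
Conditions: NBS (1.0 equiv), CH2Cl2, 0 °C to rt
Reagents that add atoms: N-bromosuccinimide, O=C1CCC(=O)N1Br
Why: Electrophilic alpha-bromination of an enolised 1,3-diketone: C2, flanked by both carbonyls, is by far the most nucleophilic carbon, and with one equivalent of NBS in the cold the reaction should stop at the monobromide because any 2,2-dibromide passes a bromine back to unreacted 1.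

Step 2
Reactants: 2 2-bromocyclohexane-1,3-dione
Product: 3 2,3-dibromocyclohex-2-en-1-one
Conditions: (COBr)2 (1.2 equiv), DMF (cat.), CH2Cl2, 0 °C to rt; cold aq. NaHCO3 work-up
Reagents that add atoms: oxalyl bromide, O=C(Br)C(=O)Br
Why: Vilsmeier-type conversion of a vinylogous acid into a vinylogous acyl bromide: the bromoiminium salt formed from (COBr)2 and DMF activates the enol oxygen, bromide adds at C3 and expels DMF, and since C1 and C3 of 2 are equivalent only one regioisomer can arise.

Step 3
Reactants: 3 2,3-dibromocyclohex-2-en-1-one
Product: 6 2,3-dibromo-6-diazocyclohex-2-en-1-one, via lithium dienolate 4 (not isolated), via trifluoroacetyl ketone 5 (not isolated)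
Conditions: LiN(SiMe3)2 (1.1 equiv), THF, −78 °C; CF3CO2CH2CF3 (1.2 equiv), −78 °C; cold 5% HCl work-up, crude 5; then p-ABSA (1.3 equiv), Et3N (1.5 equiv), H2O (1 equiv), MeCN, 0 °C to rt, dark; 6 kept cold and used promptly
Reagents that add atoms: 4-acetamidobenzenesulfonyl azide (p-ABSA), CC(=O)Nc1ccc(cc1)S(=O)(=O)N=[N+]=[N-]; 2,2,2-trifluoroethyl trifluoroacetate, O=C(OCC(F)(F)F)C(F)(F)F (its CF3CO group is held only by 5)
Why: Detrifluoroacetylative (Regitz-type) diazo transfer, the standard entry to alpha-prime-diazo enones: the bulky amide removes the kinetic C6 proton at −78 °C instead of adding to C3, the dienolate is C-acylated at once by the activated ester, and the acidic diketone 5 takes the diazo group from the sulfonyl azide while its trifluoroacetyl group leaves on the sulfonamide nitrogen.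

Step 4
Reactants: 6 2,3-dibromo-6-diazocyclohex-2-en-1-one; 7 2,4-dibromophenol
Product: 8 (±)-2,3-dibromo-6-(2,4-dibromophenoxy)cyclohex-2-en-1-one
Conditions: 7 (3 equiv), Rh2(OAc)4 (1 mol %), 4 Å MS, CH2Cl2, 0 °C to rt, 6 in CH2Cl2 added by syringe pump over 4 h; excess 7 removed on silica gel, no basic wash
Reagents that add atoms: none
Why: Rh2(OAc)4 expels N2 from 6 to give an electrophilic rhodium carbenoid at C6, the neutral hydroxyl oxygen of 7 adds to it to form an oxonium ylide, and a proton shift from oxygen to C6 releases the alpha-aryloxy ketone and the catalyst. The closest known reaction type is this same dirhodium-catalysed O–H insertion of alpha-diazo ketones, cyclic alpha-prime-diazo enones included, into phenols. No ring is closed; rings A and B, both present beforehand, are only joined through the new C6–O bond. The one new stereocentre, C6, forms without any controlling element and 8 is racemic, which is harmless because C6 becomes sp2 in step 5. The selectivity needed is O–H capture ahead of 1,2-hydride migration from C5, carbene dimerisation, water insertion and attack on ring B; it is secured by the large standing excess of 7 with slow addition of 6, by the sieves, by the ring, which holds the C1 carbonyl in the plane of the carbenoid and so leaves both faces of C6 open to the incoming phenol, and by the two bromines that deactivate ring B, whose only free ortho carbon is C6'. Since neither phenoxide nor a copper or palladium catalyst is present, C3 of the vinylogous acyl bromide and all four C–Br bonds should stay intact.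

Step 5
Reactants: 8 (±)-2,3-dibromo-6-(2,4-dibromophenoxy)cyclohex-2-en-1-one
Product: 9 tert-butyl{[5,6-dibromo-2-(2,4-dibromophenoxy)cyclohexa-1,5-dien-1-yl]oxy}dimethylsilane (cross-conjugated dienol ether, double bonds C1=C6 and C2=C3)
Conditions: Et3N (2.0 equiv), TBSOTf (1.3 equiv), CH2Cl2, −78 to 0 °C; cold aq. NaHCO3 work-up, plug of Et3N-deactivated silica
Reagents that add atoms: tert-butyldimethylsilyl triflate, CC(C)(C)[Si](C)(C)OS(=O)(=O)C(F)(F)F
Why: Soft enolisation, the standard way from cyclohexenones to 2-silyloxy-1,3-cyclohexadienes: the silyl triflate activates the C1 carbonyl and Et3N removes the C6 proton (kinetic alpha-prime site, further acidified by the aryloxy oxygen), which erases the C6 stereocentre and places the aryloxy group on an sp2 carbon from which it can no longer be eliminated, while strong or aqueous base that could trigger loss of HBr or of 7 is avoided.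

Step 6
Reactants: 9 tert-butyl{[5,6-dibromo-2-(2,4-dibromophenoxy)cyclohexa-1,5-dien-1-yl]oxy}dimethylsilane
Product: 11 2,3-dibromo-6-(2,4-dibromophenoxy)phenol (target), via aryl silyl ether 10 (not isolated)
Conditions: DDQ (1.2 equiv), PhMe, rt to 40 °C; filter through Celite, evaporate; then Bu4NF (1.1 equiv), AcOH (1.2 equiv), THF, 0 °C
Reagents that add atoms: none
Why: DDQ dehydrogenation of a 1,3-cyclohexadiene: hydride leaves C5 (cation stabilised by the silyloxy oxygen at C1) or C4 (stabilised by the aryloxy oxygen at C6), loss of the adjacent proton aromatises ring A without any electrophilic bromine that could attack the free C4 position para to oxygen, and acetic acid-buffered fluoride then cleaves the electron-poor aryl silyl ether.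

Compound list
1 | cyclohexane-1,3-dione | O=C1CCCC(=O)C1 | starting material
2 | 2-bromocyclohexane-1,3-dione | O=C1CCCC(=O)C1Br | intermediate
3 | 2,3-dibromocyclohex-2-en-1-one | O=C1CCCC(Br)=C1Br | intermediate
4 | lithium 5,6-dibromocyclohexa-1,5-dien-1-olate (kinetic dienolate of 3, not isolated) | [Li+].[O-]C1=CCCC(Br)=C1Br | intermediate
5 | 2,3-dibromo-6-(trifluoroacetyl)cyclohex-2-en-1-one (racemic keto form, largely enolised, carried on crude) | O=C1C(C(=O)C(F)(F)F)CCC(Br)=C1Br | intermediate
6 | 2,3-dibromo-6-diazocyclohex-2-en-1-one | O=C1C(=[N+]=[N-])CCC(Br)=C1Br | intermediate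
7 | 2,4-dibromophenol | Oc1ccc(Br)cc1Br | starting material
8 | (±)-2,3-dibromo-6-(2,4-dibromophenoxy)cyclohex-2-en-1-one | O=C1C(Oc2ccc(Br)cc2Br)CCC(Br)=C1Br | intermediate
9 | tert-butyl{[5,6-dibromo-2-(2,4-dibromophenoxy)cyclohexa-1,5-dien-1-yl]oxy}dimethylsilane | CC(C)(C)[Si](C)(C)OC1=C(Oc2ccc(Br)cc2Br)CCC(Br)=C1Br | intermediate
10 | tert-butyl[2,3-dibromo-6-(2,4-dibromophenoxy)phenoxy]dimethylsilane (carried on crude) | CC(C)(C)[Si](C)(C)Oc1c(Oc2ccc(Br)cc2Br)ccc(Br)c1Br | intermediate
11 | 2,3-dibromo-6-(2,4-dibromophenoxy)phenol (achiral) | Oc1c(Oc2ccc(Br)cc2Br)ccc(Br)c1Br | target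

Total step count: 6 steps (steps 3 and 6 are telescoped sequences whose intermediates are carried on without purification).
Longest linear sequence: 6 steps, from 1 to 11; 7 is bought and enters in step 4.

Steps most likely to fail

Step 4. Migration of a C5 hydride to the carbenoid carbon followed by enolisation, carbene dimerisation or insertion into adventitious water may outrun capture by the weakly nucleophilic, ortho-hindered phenol. The fallback sets out from 3 (through dienolate 4) and comes back at 8. It makes the C6–O bond by substitution at a C6 alcohol in place of carbenoid capture. Dienolate 4, generated as in step 3, is hydroxylated with 3-phenyl-2-(phenylsulfonyl)oxaziridine (THF, −78 °C) to racemic 2,3-dibromo-6-hydroxycyclohex-2-en-1-one F1. A Mitsunobu reaction of F1 with phenol 7 (PPh3, DIAD, PhMe, 0 °C) then gives 8. The acidity of 7 suits this reaction, and no free phenoxide accumulates that could attack C3.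

Step 3. The amide, or later the amine and water, may add at C3 with loss of the C3 bromine, or deprotonation may occur at C4 in place of C6. The fallback sets out from 3 and comes back at 5. It replaces the strong base with soft enolisation. TMSOTf and Et3N (CH2Cl2, 0 °C) convert 3 into [(5,6-dibromocyclohexa-1,5-dien-1-yl)oxy]trimethylsilane F2. C6 of F2 is acylated by trifluoroacetic anhydride (CH2Cl2, −20 to 0 °C) with loss of the silyl group to give 5, which enters the azide stage of step 3 unchanged.

Step 6. Hydride abstraction from the bromine-deactivated diene may be slow, and the acidic hydroquinone may protodesilylate the dienol ether. The regenerated enone can then aromatise in the wrong sense by loss of HBr or of the phenol. The fallback sets out from 9 and comes back at 11. It dehydrogenates by selenoxide elimination instead of hydride abstraction.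
- PhSeCl (CH2Cl2, −78 °C) attacks C6 of 9 to give racemic 2,3-dibromo-6-(2,4-dibromophenoxy)-6-(phenylselanyl)cyclohex-2-en-1-one F3.
- H2O2 and pyridine (CH2Cl2, 0 °C) oxidise it to 2,3-dibromo-6-(2,4-dibromophenoxy)-6-(phenylseleninyl)cyclohex-2-en-1-one F4.
- F4 undergoes syn elimination towards C5–H to 2,3-dibromo-6-(2,4-dibromophenoxy)cyclohexa-2,5-dien-1-one F5, the keto tautomer of 11.
- F5 enolises directly to 11, so the silyl ether 10 is bypassed.

Further compounds
F1 | step 4 | (±)-2,3-dibromo-6-hydroxycyclohex-2-en-1-one | O=C1C(O)CCC(Br)=C1Br
F2 | step 3 | [(5,6-dibromocyclohexa-1,5-dien-1-yl)oxy]trimethylsilane | C[Si](C)(C)OC1=CCCC(Br)=C1Br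
F3 | step 6 | (±)-2,3-dibromo-6-(2,4-dibromophenoxy)-6-(phenylselanyl)cyclohex-2-en-1-one | O=C1C(Oc2ccc(Br)cc2Br)([Se]c2ccccc2)CCC(Br)=C1Br
F4 | step 6 | 2,3-dibromo-6-(2,4-dibromophenoxy)-6-(phenylseleninyl)cyclohex-2-en-1-one (mixture of diastereomers, racemic) | O=C1C(Oc2ccc(Br)cc2Br)([Se](=O)c2ccccc2)CCC(Br)=C1Br
F5 | step 6 | 2,3-dibromo-6-(2,4-dibromophenoxy)cyclohexa-2,5-dien-1-one | O=C1C(Oc2ccc(Br)cc2Br)=CCC(Br)=C1Br
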